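**Plan**
1. Retrosynthetic cuts, in order: the three O–CH2Ph protecting-group bonds; then the C4–C5 CH2–CH2 bond of the C14 tether (C1 on the methoxy-bearing ring A, C14 on the resorcinol ring B); last the two aryl–alkyl bonds ring A–C1 and ring B–C14.
2. Enabling feature: C2–C13 are an unbranched, heteroatom-free run of methylenes, so C4 and C5 have like polarity and carry no handle. Each can arise as an unstabilised primary radical from a carboxylic acid one carbon longer, with CO2 as traceless handle. From the C4 radical the benzylic C1–H is reachable only by a strained 1,4-shift.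
3. The cut gives a C4 and a C10 arm, that is pent-4-enoate and undec-10-enoate minus CO2. It also separates the mono-O-methylated ring A from ring B, so the OMe/OH pattern is bought with 3-bromo-5-methoxyphenol and no selective methylation is needed.
4. Forward: each bromophenol is benzylated, then joined to its ω-alkenoate by hydroboration/B-alkyl Suzuki coupling with saponification in the same flask, then activated as the N-hydroxyphthalimide ester. The two esters are united at a nickel cathode with loss of two CO2, and hydrogenolysis frees the three phenols.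
5. No ring is built, since both arenes are bought. The target has no stereocentre and no C=C, so there is no stereochemistry to set.

Key step: step 7

Assumption: the SMILES contains no stereogenic element, so the compound is achiral and the demand for a single enantiomer is met by the constitution alone.

**Step 1**
Reactants: 1 3-bromo-5-methoxyphenol
Product: 2 1-(benzyloxy)-3-bromo-5-methoxybenzene
Conditions: BnBr, K2CO3, DMF, rt to 50 °C
Reagents that add atoms: benzyl bromide, BrCc1ccccc1
Why: Williamson ether synthesis on the phenoxide leaves the aryl bromide and the methyl ether untouched, and benzyl is chosen because it survives borane, base and cathodic nickel and leaves at the end without touching the O-methyl group.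

**Step 2**
Reactants: 2 1-(benzyloxy)-3-bromo-5-methoxybenzene; 3 methyl pent-4-enoate; 4 9-borabicyclo[3.3.1]nonane (9-BBN)
Product: 7 5-[3-(benzyloxy)-5-methoxyphenyl]pentanoic acid, via alkylborane 5 (not isolated), via methyl ester 6 (not isolated)
Conditions: 3, 9-BBN, THF, 0 °C to rt; then 2, PdCl2(dppf) (cat.), aq K3PO4, THF/DMF, 60 °C; then LiOH, MeOH/H2O, rt; HCl work-up
Reagents that add atoms: lithium hydroxide, [Li+].[OH-]
Why: anti-Markovnikov hydroboration of the terminal alkene with 9-BBN (which spares the ester) and B-alkyl Suzuki–Miyaura coupling form the ring A–C1 bond, helped by both oxygens of 2 being meta to bromine so that oxidative addition is not slowed, and saponification in the same flask allows purification by acid–base extraction.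

**Step 3**
Reactants: 7 5-[3-(benzyloxy)-5-methoxyphenyl]pentanoic acid
Product: 8 1,3-dioxoisoindolin-2-yl 5-[3-(benzyloxy)-5-methoxyphenyl]pentanoate
Conditions: N-hydroxyphthalimide, DIC, DMAP (cat.), CH2Cl2, rt
Reagents that add atoms: N-hydroxyphthalimide, O=C1c2ccccc2C(=O)N1O
Why: Steglich-type carbodiimide esterification turns the acid into a stable redox-active ester whose N–O bond accepts an electron easily, and this activating group is lost again in step 7.

**Step 4**
Reactants: 9 5-bromobenzene-1,3-diol (5-bromoresorcinol)
Product: 10 1,3-bis(benzyloxy)-5-bromobenzene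
Conditions: BnBr (2.2 equiv), K2CO3, DMF, rt to 50 °C
Reagents that add atoms: benzyl bromide, BrCc1ccccc1
Why: a double Williamson ether synthesis masks both phenols of ring B with a group different from the methyl ether of ring A, so that the two rings stay distinguishable to the end.

**Step 5**
Reactants: 10 1,3-bis(benzyloxy)-5-bromobenzene; 11 methyl undec-10-enoate; 4 9-borabicyclo[3.3.1]nonane (9-BBN)
Product: 14 11-[3,5-bis(benzyloxy)phenyl]undecanoic acid, via alkylborane 12 (not isolated), via methyl ester 13 (not isolated)
Conditions: 11, 9-BBN, THF, 0 °C to rt; then 10, PdCl2(dppf) (cat.), aq K3PO4, THF/DMF, 60 °C; then LiOH, MeOH/THF/H2O, 40 °C; HCl work-up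
Reagents that add atoms: lithium hydroxide, [Li+].[OH-]
Why: the same hydroboration/B-alkyl Suzuki–Miyaura/saponification sequence as in step 2 forms the ring B–C14 bond from a classical substrate for this coupling.

**Step 6**
Reactants: 14 11-[3,5-bis(benzyloxy)phenyl]undecanoic acid
Product: 15 1,3-dioxoisoindolin-2-yl 11-[3,5-bis(benzyloxy)phenyl]undecanoate
Conditions: N-hydroxyphthalimide, DIC, DMAP (cat.), CH2Cl2, rt
Reagents that add atoms: N-hydroxyphthalimide, O=C1c2ccccc2C(=O)N1O
Why: Steglich-type carbodiimide esterification as in step 3 gives the second redox-active ester.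

**Step 7**
Reactants: 8 1,3-dioxoisoindolin-2-yl 5-[3-(benzyloxy)-5-methoxyphenyl]pentanoate; 15 1,3-dioxoisoindolin-2-yl 11-[3,5-bis(benzyloxy)phenyl]undecanoate
Product: 16 1-(benzyloxy)-3-{14-[3,5-bis(benzyloxy)phenyl]tetradecyl}-5-methoxybenzene
Conditions: 8 (3 equiv), 15 (1 equiv), NiCl2·6H2O (20 mol %), 2,2':6',2''-terpyridine (20 mol %), NaI, DMF, undivided cell, Zn anode/Ni-foam cathode, constant current, rt; aq HCl work-up
Reagents that add atoms: none
Why: Cathodically formed low-valent (terpyridine)nickel passes one electron to each N-(acyloxy)phthalimide, whose radical anion loses phthalimide anion and CO2, so that 8 gives the primary 4-arylbutyl radical and 15 the primary 10-aryldecyl radical; capture of both at nickel gives a dialkylnickel(III) species whose reductive elimination forms the C4–C5 CH2–CH2 bond, while the zinc anode supplies the two electrons. The closest known reaction type is the nickel-electrocatalytic doubly decarboxylative C(sp3)–C(sp3) cross-coupling of two redox-active esters, which is established for primary/primary pairs. No ring is closed and no stereocentre is formed. The selectivity needed is cross- over homo-coupling, which for two like primary radicals is only statistical; it is biased by the threefold excess of the smaller ester 8, and the three possible products carry two, three and four benzyl ethers (two, three and four free OH after step 8), so they should be separable at 16 or at the latest at 17. Chemoselectivity comes from working at the cathode, because the two 1,3-dioxygenated rings would be oxidised well below the potential of an anodic Kolbe coupling, whereas they and the benzyl ethers are inert at the potential at which the phthalimide esters are reduced. The 4-arylbutyl radical has only slow escape routes (a 1,4-H shift from C1 through a five-membered transition state, and slow ipso or ortho attack on ring A), any such loss falls on the partner used in excess, and the tridentate ligand holds back β-hydride elimination.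

**Step 8**
Reactants: 16 1-(benzyloxy)-3-{14-[3,5-bis(benzyloxy)phenyl]tetradecyl}-5-methoxybenzene
Product: 17 5-[14-(3-hydroxy-5-methoxyphenyl)tetradecyl]benzene-1,3-diol (target)
Conditions: H2 (1 atm), 10 % Pd/C, EtOAc/MeOH, rt
Reagents that add atoms: none
Why: catalytic hydrogenolysis cleaves the three benzylic C–O bonds, while the aryl methyl ether, both arenes and the saturated chain are inert under these mild conditions.

**Compound list**
1 | 3-bromo-5-methoxyphenol | COc1cc(O)cc(Br)c1 | starting material
2 | 1-(benzyloxy)-3-bromo-5-methoxybenzene | COc1cc(Br)cc(OCc2ccccc2)c1 | intermediate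
3 | methyl pent-4-enoate | COC(=O)CCC=C | starting material
4 | 9-borabicyclo[3.3.1]nonane (9-BBN) | B1C2CCCC1CCC2 | starting material
5 | methyl 5-(9-borabicyclo[3.3.1]nonan-9-yl)pentanoate | COC(=O)CCCCB1C2CCCC1CCC2 | intermediate
6 | methyl 5-[3-(benzyloxy)-5-methoxyphenyl]pentanoate | COC(=O)CCCCc1cc(OC)cc(OCc2ccccc2)c1 | intermediate
7 | 5-[3-(benzyloxy)-5-methoxyphenyl]pentanoic acid | OC(=O)CCCCc1cc(OC)cc(OCc2ccccc2)c1 | intermediate
8 | 1,3-dioxoisoindolin-2-yl 5-[3-(benzyloxy)-5-methoxyphenyl]pentanoate | O=C(CCCCc1cc(OC)cc(OCc2ccccc2)c1)ON1C(=O)c2ccccc2C1=O | intermediate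
9 | 5-bromobenzene-1,3-diol | Oc1cc(O)cc(Br)c1 | starting material
10 | 1,3-bis(benzyloxy)-5-bromobenzene | Brc1cc(OCc2ccccc2)cc(OCc2ccccc2)c1 | intermediate
11 | methyl undec-10-enoate | COC(=O)CCCCCCCCC=C | starting material
12 | methyl 11-(9-borabicyclo[3.3.1]nonan-9-yl)undecanoate | COC(=O)CCCCCCCCCCB1C2CCCC1CCC2 | intermediate
13 | methyl 11-[3,5-bis(benzyloxy)phenyl]undecanoate | COC(=O)CCCCCCCCCCc1cc(OCc2ccccc2)cc(OCc2ccccc2)c1 | intermediate
14 | 11-[3,5-bis(benzyloxy)phenyl]undecanoic acid | OC(=O)CCCCCCCCCCc1cc(OCc2ccccc2)cc(OCc2ccccc2)c1 | intermediate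
15 | 1,3-dioxoisoindolin-2-yl 11-[3,5-bis(benzyloxy)phenyl]undecanoate | O=C(CCCCCCCCCCc1cc(OCc2ccccc2)cc(OCc2ccccc2)c1)ON1C(=O)c2ccccc2C1=O | intermediate
16 | 1-(benzyloxy)-3-{14-[3,5-bis(benzyloxy)phenyl]tetradecyl}-5-methoxybenzene | COc1cc(OCc2ccccc2)cc(CCCCCCCCCCCCCCc2cc(OCc3ccccc3)cc(OCc3ccccc3)c2)c1 | intermediate
17 | 5-[14-(3-hydroxy-5-methoxyphenyl)tetradecyl]benzene-1,3-diol | COc1cc(O)cc(CCCCCCCCCCCCCCc2cc(O)cc(O)c2)c1 | target

Total step count: 8. Longest linear sequence: 5 (steps 1, 2, 3, 7, 8 or steps 4, 5, 6, 7, 8).

**Steps most likely to fail**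

**Step 7.** Homocoupling may consume the limiting ester. The radicals may be reduced early by hydrogen abstraction from the solvent, or lost by β-hydride elimination at nickel. The three closely related ethers may also be hard to separate.

The fallback sets out from 2, 4 and 15 and returns at 16. It forms the same C4–C5 bond from partners of unlike role, by a nickel-catalysed decarboxylative Negishi-type alkyl–alkyl coupling.
- But-3-en-1-ol and 9-BBN 4 (2.2 equiv, THF) should give 9-[4-(9-borabicyclo[3.3.1]nonan-9-yloxy)butyl]-9-borabicyclo[3.3.1]nonane F1.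
- F1 is coupled in the same flask with 2 (PdCl2(dppf), aq K3PO4, THF/DMF, 60 °C) to 4-[3-(benzyloxy)-5-methoxyphenyl]butan-1-ol F2.
- An Appel reaction (CBr4, PPh3, CH2Cl2, 0 °C) leads to 1-(benzyloxy)-3-(4-bromobutyl)-5-methoxybenzene F3.
- Magnesium in THF gives {4-[3-(benzyloxy)-5-methoxyphenyl]butyl}magnesium bromide F4.
- ZnCl2 (0.5 equiv) converts F4 into bis{4-[3-(benzyloxy)-5-methoxyphenyl]butyl}zinc F5.
- F5 and 15 with NiCl2·glyme and 4,4'-di-tert-butyl-2,2'-bipyridine in THF/DMF at rt should give 16.

Only 15 delivers a radical here, and the other carbon reaches nickel as a nucleophile, so no statistical mixture arises.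

**Step 2.** Transmetalation of the alkylborane may be slow, so that protodeboronation, alkene isomerisation after β-hydride elimination and hydrodebromination of 2 compete. Boron residues may also follow the acid through the extraction.

**Step 5.** The same competition between slow transmetalation and borane decomposition applies. In addition, the long-chain carboxylate may form emulsions during the acid–base work-up.

The fallback sets out from 10 and returns at 14. It reverses the roles, using an aryl nucleophile and an alkyl electrophile.
- 10 and magnesium (THF, reflux) give [3,5-bis(benzyloxy)phenyl]magnesium bromide F6.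
- 11-Bromoundecanoic acid is deprotonated with MeMgCl (THF, −20 °C) to chloromagnesium 11-bromoundecanoate F7.
- Copper-catalysed Grignard–alkyl bromide coupling of F6 with F7 (Li2CuCl4 cat., THF/NMP, 0 °C) should give 14 after acidic work-up.

**Further compounds**
F1 | step 7 | 9-[4-(9-borabicyclo[3.3.1]nonan-9-yloxy)butyl]-9-borabicyclo[3.3.1]nonane | C(CCCB1C2CCCC1CCC2)OB1C2CCCC1CCC2
F2 | step 7 | 4-[3-(benzyloxy)-5-methoxyphenyl]butan-1-ol | OCCCCc1cc(OC)cc(OCc2ccccc2)c1
F3 | step 7 | 1-(benzyloxy)-3-(4-bromobutyl)-5-methoxybenzene | BrCCCCc1cc(OC)cc(OCc2ccccc2)c1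
F4 | step 7 | {4-[3-(benzyloxy)-5-methoxyphenyl]butyl}magnesium bromide | Br[Mg]CCCCc1cc(OC)cc(OCc2ccccc2)c1
F5 | step 7 | bis{4-[3-(benzyloxy)-5-methoxyphenyl]butyl}zinc | COc1cc(CCCC[Zn]CCCCc2cc(OC)cc(OCc3ccccc3)c2)cc(OCc2ccccc2)c1
F6 | step 5 | [3,5-bis(benzyloxy)phenyl]magnesium bromide | Br[Mg]c1cc(OCc2ccccc2)cc(OCc2ccccc2)c1
F7 | step 5 | chloromagnesium 11-bromoundecanoate | [Mg+2].[Cl-].[O-]C(=O)CCCCCCCCCCBr
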